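(The readings stem from a simulated flask on assumed constants, noise included.)

In the first 3.00 h of the cedar run the starting material drops to 20% of its charge, and after that it falls slowly, so I reckon with the fraction left on that slow rung.

| flask | starting material | coupling partner | remark | time |
|---|---|---|---|---|
| cedar | 0.15 M | 0.40 M | run made earlier |  |
| west | 0.10 M | 0.400 M |  | 3.0 d |
| north-west | 0.10 M | 0.800 M |  | 3.0 d |
| north | 0.10 M | 1.50 M |  | 3.0 d |

cedar run (percent of the starting material charged)

| time / h | target / % | starting material / % |
|---|---|---|
| 3.00 | 0 | 20 |
| 8.00 | 5 | 18 |
| 20.0 | 16 | 16 |
| 40.0 | 26 | 11 |

(standard deviation of a reading: 1.5 percentage points)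

- candidate steps: target <-> isomer of the product; coupling partner + intermediate B <-> intermediate C; coupling partner + intermediate A -> side product B; intermediate B -> target; intermediate A <-> intermediate B; starting material + coupling partner <-> intermediate A; starting material <-> side product A
- "hardly changes" means that all values lie within two and a half points (for a concentration: within two and a half percent of the largest)

1. [target] at the end for west, north-west, north, in this order
2. how the row runs (falls, then rises / rises, then falls / hardly changes / falls all the way / rises all the way)

The first and last cedar readings of the starting material give my drain rate 0.0162 /h, the fall per hour in the logarithm of the fraction left. It is a reading with the scatter of its two points, and it means a half-life of 42.9 h.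

| Rung | Time | Cedar run |
|---|---|---|
| fast fall | by 3.00 h | starting material 20%, target 0% |
| lag | by 8.00 h | target 5% |
| slow drain | half-life 42.9 h | by 40.0 h: starting material 11%, target 26% |

The half-life is shorter than the 3.0 d asked for, so west, with the partner charge of cedar, should keep 32.8% of its fraction at 3.00 h. I assume the drain rate is proportional to the partner charge, so that the fall is pseudo-first-order at each charge; this is a guess, since cedar shows one charge. The partner ratio then becomes a power on the fraction left: 10.8% in north-west and 1.53% in north.

By its readings, cedar made 57.8% target per fraction spent, so I reckon 0.0388 M for west. From west to north the fraction spent grows by a factor 1.47, less than the partner's factor 3.75. The candidate step from coupling partner and intermediate A to side product B runs faster with more partner, and I expect this loss to pull the row down.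

The forecast gives 0.04 M, 0.034 M and 0.025 M, a row that falls all the way, holding that “Extra partner cannot help much”.

The flasks give 0.0376 M, 0.0374 M and 0.0287 M, a row that falls all the way.

    target ⇌ isomer of the product (K = 0.490, k = 0.0490 /h)
    coupling partner + intermediate B ⇌ intermediate C (K = 2.60 /M, k = 0.0530 /M/h)
    coupling partner + intermediate A → side product B (k = 0.140 /M/h)
    intermediate B → target (k = 0.180 /h)
    intermediate A ⇌ intermediate B (K = 1.30, k = 0.670 /h)
    starting material + coupling partner ⇌ intermediate A (K = 22.0 /M, k = 0.270 /M/h)
    starting material ⇌ side product A (K = 3.20, k = 1.40 /h)

At 3.00 d, side product B stands at 15.5% in west and 50.1% in north. Between 1.50 d and 3.00 d, west keeps 51.6% of its starting material, and the drain rate gives 55.8%. Over the same span north-west keeps 25.5%, and the drain rate scaled by the partner ratio gives 31.2%.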